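**Plan**

- Cuts: the polyene at C11'=C12' (last Wittig) and at C11=C12 (Wittig with the C10 trienedial); each end group at its C9 carbonyl and at its arm alkene (C=CMe2 or C=C(CH2OH)2); and in each ring the C1–C6 bond.
- Feature: ring A (prenyl arm) and ring B (diol arm, opposite configuration) each contain C1 with its two methyl groups, the stereocentre C2 with the first two arm carbons, C3, C4 and C5 with its methyl group in the connectivity of the keto aldehyde from ring opening of limonene 1,2-oxide. Once C6–C9 are attached to C5 (ethynylation, Saucy–Marbet rearrangement), C1–C6 is the only ring bond missing.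
- Forward order: acid cyclization of the acyclic trienone acetates closes ring A (step 6) and ring B (step 19). Ring A is grown to a C15 phosphonium salt, a C30 aldehyde and the C30 phosphonium salt 19. Ring B is grown to a C15 nitrile, receives its arm alkene and becomes dienal diol 37. Compounds 19 and 37 are joined last.
- Stereochemistry: C2 (R) is taken from (4R)-limonene oxide and C2' (S) from (4S)-limonene oxide and both are only carried. No stereocentre is created. E-alkenes come from E-selective olefinations and thermal equilibration.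

Key step: step 6

Remark on the chemistry: centres that are erased later (epoxide carbons of 1 and 20, carbinol carbons of 4, 5, 7, 11–13 and 23–25, allene axes of 8 and 26) are carried as mixtures and left undefined in the SMILES; 9 and 27 should form as 6E/6Z mixtures that converge in the cyclization, and the 6E isomer is listed.

**Route**

Step 1
Reactants: 1 (4R)-limonene 1,2-oxide (cis/trans mixture)
Product: 2 (3R)-6-oxo-3-(prop-1-en-2-yl)heptanal
Conditions: HIO4·2H2O, THF/H2O, 0 °C → rt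
Reagents that add atoms: water, O
Why: Epoxide hydrolysis followed by periodate glycol cleavage opens the ring between the two former alkene carbons and should leave the isopropenyl group and the stereocentre, which is β to the new aldehyde, untouched.

Step 2
Reactants: 2 (3R)-6-oxo-3-(prop-1-en-2-yl)heptanal
Product: 3 (5R)-7-hydroxy-5-(prop-1-en-2-yl)heptan-2-one
Conditions: NaBH(OAc)3, PhH, 80 °C
Reagents that add atoms: none
Why: Chemoselective hydride reduction, since the attenuated acyloxyborohydride reduces aldehydes but not ketones.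

Step 3
Reactants: 3 (5R)-7-hydroxy-5-(prop-1-en-2-yl)heptan-2-one
Product: 4 (3R)-6-methyl-3-(prop-1-en-2-yl)oct-7-yne-1,6-diol
Conditions: HC≡CMgBr (3 equiv), THF, 0 °C → rt; then H2O
Reagents that add atoms: ethynylmagnesium bromide, C#C[Mg]Br
Why: Grignard 1,2-addition of the acetylide to the methyl ketone after deprotonation of the primary alcohol; the new carbinol centre forms without control and is erased in step 5.

Step 4
Reactants: 4 (3R)-6-methyl-3-(prop-1-en-2-yl)oct-7-yne-1,6-diol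
Product: 5 (3R)-6-hydroxy-6-methyl-3-(prop-1-en-2-yl)oct-7-yn-1-yl acetate
Conditions: Ac2O (1.1 equiv), pyridine, CH2Cl2, 0 °C
Reagents that add atoms: acetic anhydride, CC(=O)OC(C)=O
Why: Acylation distinguishes the primary alcohol from the hindered tertiary propargylic alcohol and installs the acetate arm that has to be a spectator in step 6.

Step 5
Reactants: 5 (3R)-6-hydroxy-6-methyl-3-(prop-1-en-2-yl)oct-7-yn-1-yl acetate; 6 2-methoxypropene
Product: 9 (3R,6E,8E)-6-methyl-10-oxo-3-(prop-1-en-2-yl)undeca-6,8-dien-1-yl acetate, via propargyl isopropenyl ether 7 (not isolated), via allenyl ketone 8 (not isolated)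
Conditions: 6 (4 equiv), p-TsOH (cat.), toluene, sealed vessel, 100 °C; then DBU (0.3 equiv), 0 °C → rt
Reagents that add atoms: none
Why: Saucy–Marbet rearrangement, in which acid-catalysed vinyl ether exchange gives 7, its [3,3]-sigmatropic shift gives 8, and base-mediated allene-to-diene isomerization should deliver the conjugated dienone without cleaving the acetate.

Step 6
Reactants: 9 (3R,6E,8E)-6-methyl-10-oxo-3-(prop-1-en-2-yl)undeca-6,8-dien-1-yl acetate
Product: 10 2-[(1R)-2,2,4-trimethyl-3-[(E)-3-oxobut-1-en-1-yl]cyclohex-3-en-1-yl]ethyl acetate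
Conditions: conc. H2SO4, CH2Cl2, −20 °C, short contact; then ice
Reagents that add atoms: none
Why: Protonation of the 1,1-disubstituted alkene of 9 at its CH2 terminus generates the tertiary cation at C1, C6 of the trisubstituted C5=C6 alkene bonds to it, and the C5 cation so formed sheds the proton on C6, which leaves the tetrasubstituted ring alkene conjugated with the enone. The closest known reaction type is the acid-mediated cation–olefin cyclization of pseudoionone to β-ionone. Ring A closes in a 6-endo-trig mode through a chair-like arrangement of the tether. No stereocentre is formed; the C2 centre next to the cation only has to survive, which requires ring closure to outrun 1,2-hydride shift and deprotonation to the isopropylidene isomer, and the short tether, the low temperature and the brief contact time should favour closure. The position of the ring alkene is under thermodynamic control, because strong acid funnels any α- or γ-isomer into the conjugated β-isomer, and the 6E and 6Z isomers of 9 give the same cation. The arm is carried as an acetate because it offers no second alkene to compete for the proton and, once protonated, is too poor a nucleophile to trap the cation as a cyclic ether.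

Step 7
Reactants: 10 2-[(1R)-2,2,4-trimethyl-3-[(E)-3-oxobut-1-en-1-yl]cyclohex-3-en-1-yl]ethyl acetate
Product: 11 (1E)-1-[(5R)-5-(2-hydroxyethyl)-2,6,6-trimethylcyclohex-1-en-1-yl]-3-methylpenta-1,4-dien-3-ol
Conditions: CH2=CHMgBr (4 equiv), THF, −20 → 0 °C; then H2O
Reagents that add atoms: vinylmagnesium bromide, C=C[Mg]Br
Why: Grignard 1,2-addition to the dienone carbonyl gives the tertiary vinyl carbinol while two further equivalents cleave the acetate; the carbinol centre is uncontrolled and disappears in step 10.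

Step 8
Reactants: 11 (1E)-1-[(5R)-5-(2-hydroxyethyl)-2,6,6-trimethylcyclohex-1-en-1-yl]-3-methylpenta-1,4-dien-3-ol
Product: 12 2-[(1R)-3-[(1E)-3-hydroxy-3-methylpenta-1,4-dien-1-yl]-2,2,4-trimethylcyclohex-3-en-1-yl]acetaldehyde
Conditions: SO3·pyridine, DMSO, i-Pr2NEt, CH2Cl2, 0 °C
Reagents that add atoms: none
Why: Parikh–Doering oxidation converts only the primary alcohol, since the tertiary bis-allylic alcohol cannot be oxidised and the amine-buffered medium avoids its ionisation.

Step 9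
Reactants: 12 2-[(1R)-3-[(1E)-3-hydroxy-3-methylpenta-1,4-dien-1-yl]-2,2,4-trimethylcyclohex-3-en-1-yl]acetaldehyde
Product: 13 (1E)-3-methyl-1-[(5R)-2,6,6-trimethyl-5-(3-methylbut-2-en-1-yl)cyclohex-1-en-1-yl]penta-1,4-dien-3-ol
Conditions: i-PrPPh3I, n-BuLi, THF, 0 °C; then 12, −78 °C → rt
Reagents that add atoms: isopropyltriphenylphosphonium iodide, CC(C)[P+](c1ccccc1)(c1ccccc1)c1ccccc1.[I-]
Why: Wittig olefination with the non-stabilised isopropylidene ylide, used in excess because of the free hydroxyl group, turns the aldehyde into the prenyl alkene, and C2 is β to the carbonyl and cannot epimerise.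

Step 10
Reactants: 13 (1E)-3-methyl-1-[(5R)-2,6,6-trimethyl-5-(3-methylbut-2-en-1-yl)cyclohex-1-en-1-yl]penta-1,4-dien-3-ol
Product: 14 [(2E,4E)-3-methyl-5-[(5R)-2,6,6-trimethyl-5-(3-methylbut-2-en-1-yl)cyclohex-1-en-1-yl]penta-2,4-dien-1-yl]triphenylphosphonium bromide
Conditions: PPh3·HBr, MeOH, 0 °C → rt
Reagents that add atoms: triphenylphosphine hydrobromide, [Br-].c1ccc(cc1)[PH+](c1ccccc1)c1ccccc1
Why: Acid-promoted ionisation of the tertiary bis-allylic alcohol gives a pentadienyl cation that PPh3 captures at the primary terminus (allylic substitution with transposition), the usual way from vinyl carbinols of the ionone series to phosphonium salts, and the isolated prenyl alkene should be inert.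

Step 11
Reactants: 14 [(2E,4E)-3-methyl-5-[(5R)-2,6,6-trimethyl-5-(3-methylbut-2-en-1-yl)cyclohex-1-en-1-yl]penta-2,4-dien-1-yl]triphenylphosphonium bromide; 15 (2E,4E,6E)-2,7-dimethylocta-2,4,6-trienedial
Product: 17 (2E,4E,6E,8E,10E,12E)-2,7,11-trimethyl-13-[(5R)-2,6,6-trimethyl-5-(3-methylbut-2-en-1-yl)cyclohex-1-en-1-yl]trideca-2,4,6,8,10,12-hexaenal, via C15 ylide 16 (not isolated)
Conditions: 15 (3 equiv), NaOMe, CH2Cl2/MeOH, 0 °C, slow addition of 14; then heptane, 90 °C
Reagents that add atoms: none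
Why: Wittig olefination of one aldehyde group of the symmetrical dialdehyde, kept in excess to suppress double condensation, forms C11=C12, and heating should equilibrate any 11Z isomer to the all-E polyene.

Step 12
Reactants: 17 (2E,4E,6E,8E,10E,12E)-2,7,11-trimethyl-13-[(5R)-2,6,6-trimethyl-5-(3-methylbut-2-en-1-yl)cyclohex-1-en-1-yl]trideca-2,4,6,8,10,12-hexaenal
Product: 18 (2E,4E,6E,8E,10E,12E)-2,7,11-trimethyl-13-[(5R)-2,6,6-trimethyl-5-(3-methylbut-2-en-1-yl)cyclohex-1-en-1-yl]trideca-2,4,6,8,10,12-hexaen-1-ol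
Conditions: NaBH4, EtOH/THF, 0 °C
Reagents that add atoms: none
Why: Borohydride 1,2-reduction of the conjugated aldehyde gives the primary polyenylic alcohol without touching the alkenes.

Step 13
Reactants: 18 (2E,4E,6E,8E,10E,12E)-2,7,11-trimethyl-13-[(5R)-2,6,6-trimethyl-5-(3-methylbut-2-en-1-yl)cyclohex-1-en-1-yl]trideca-2,4,6,8,10,12-hexaen-1-ol
Product: 19 [(2E,4E,6E,8E,10E,12E)-2,7,11-trimethyl-13-[(5R)-2,6,6-trimethyl-5-(3-methylbut-2-en-1-yl)cyclohex-1-en-1-yl]trideca-2,4,6,8,10,12-hexaen-1-yl]triphenylphosphonium bromide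
Conditions: PPh3·HBr, MeOH/CH2Cl2, 0 °C → rt, dark
Reagents that add atoms: triphenylphosphine hydrobromide, [Br-].c1ccc(cc1)[PH+](c1ccccc1)c1ccccc1
Why: Phosphonium salt formation by ionisation of the polyenylic alcohol and capture of the delocalised cation by PPh3 at the terminal carbon, which keeps the conjugation intact.

Step 14
Reactants: 20 (4S)-limonene 1,2-oxide (cis/trans mixture)
Product: 21 (3S)-6-oxo-3-(prop-1-en-2-yl)heptanal
Conditions: HIO4·2H2O, THF/H2O, 0 °C → rt
Reagents that add atoms: water, O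
Why: Epoxide hydrolysis and periodate glycol cleavage as in step 1, on the enantiomer.

Step 15
Reactants: 21 (3S)-6-oxo-3-(prop-1-en-2-yl)heptanal
Product: 22 (5S)-7-hydroxy-5-(prop-1-en-2-yl)heptan-2-one
Conditions: NaBH(OAc)3, PhH, 80 °C
Reagents that add atoms: none
Why: Chemoselective hydride reduction of the aldehyde beside the ketone as in step 2.

Step 16
Reactants: 22 (5S)-7-hydroxy-5-(prop-1-en-2-yl)heptan-2-one
Product: 23 (3S)-6-methyl-3-(prop-1-en-2-yl)oct-7-yne-1,6-diol
Conditions: HC≡CMgBr (3 equiv), THF, 0 °C → rt; then H2O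
Reagents that add atoms: ethynylmagnesium bromide, C#C[Mg]Br
Why: Grignard 1,2-addition of the acetylide to the ketone as in step 3, the uncontrolled carbinol centre being erased in step 18.

Step 17
Reactants: 23 (3S)-6-methyl-3-(prop-1-en-2-yl)oct-7-yne-1,6-diol
Product: 24 (3S)-6-hydroxy-6-methyl-3-(prop-1-en-2-yl)oct-7-yn-1-yl acetate
Conditions: Ac2O (1.1 equiv), pyridine, CH2Cl2, 0 °C
Reagents that add atoms: acetic anhydride, CC(=O)OC(C)=O
Why: Selective acylation of the primary alcohol beside the tertiary one as in step 4.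

Step 18
Reactants: 24 (3S)-6-hydroxy-6-methyl-3-(prop-1-en-2-yl)oct-7-yn-1-yl acetate; 6 2-methoxypropene
Product: 27 (3S,6E,8E)-6-methyl-10-oxo-3-(prop-1-en-2-yl)undeca-6,8-dien-1-yl acetate, via propargyl isopropenyl ether 25 (not isolated), via allenyl ketone 26 (not isolated)
Conditions: 6 (4 equiv), p-TsOH (cat.), toluene, sealed vessel, 100 °C; then DBU (0.3 equiv), 0 °C → rt
Reagents that add atoms: none
Why: Saucy–Marbet rearrangement followed by base-mediated allene-to-diene isomerization as in step 5.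

Step 19
Reactants: 27 (3S,6E,8E)-6-methyl-10-oxo-3-(prop-1-en-2-yl)undeca-6,8-dien-1-yl acetate
Product: 28 2-[(1S)-2,2,4-trimethyl-3-[(E)-3-oxobut-1-en-1-yl]cyclohex-3-en-1-yl]ethyl acetate
Conditions: conc. H2SO4, CH2Cl2, −20 °C, short contact; then ice
Reagents that add atoms: none
Why: The same acid-mediated cation–olefin cyclization as in step 6 on the enantiomer (protonation of the isopropenyl group, 6-endo closure of C1'–C6', loss of the C6' proton) should give ring B with C2' unchanged.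

Step 20
Reactants: 28 2-[(1S)-2,2,4-trimethyl-3-[(E)-3-oxobut-1-en-1-yl]cyclohex-3-en-1-yl]ethyl acetate
Product: 30 (2E,4E)-5-[(5S)-5-(2-hydroxyethyl)-2,6,6-trimethylcyclohex-1-en-1-yl]-3-methylpenta-2,4-dienenitrile, via nitrile acetate 29 (not isolated)
Conditions: (EtO)2P(O)CH2CN, NaH, THF, 0 °C → rt; then K2CO3, MeOH, rt
Reagents that add atoms: diethyl (cyanomethyl)phosphonate, CCOP(=O)(CC#N)OCC
Why: Horner–Wadsworth–Emmons olefination of the methyl ketone should give mainly the 2E nitrile (the minor 2Z isomer to be removed by chromatography), and methanolysis in the same flask frees the primary alcohol, so that the carbonyl is masked as an aldehyde precursor that tolerates the ylide of step 23.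

Step 21
Reactants: 30 (2E,4E)-5-[(5S)-5-(2-hydroxyethyl)-2,6,6-trimethylcyclohex-1-en-1-yl]-3-methylpenta-2,4-dienenitrile
Product: 31 (2E,4E)-5-[(5S)-5-(2-iodoethyl)-2,6,6-trimethylcyclohex-1-en-1-yl]-3-methylpenta-2,4-dienenitrile
Conditions: I2, PPh3, imidazole, CH2Cl2, 0 °C → rt
Reagents that add atoms: iodine, II
Why: Garegg–Samuelsson iodination, in which the alkoxyphosphonium ion of the primary alcohol is displaced by iodide in an SN2 step that does not involve C2'.

Step 22
Reactants: 31 (2E,4E)-5-[(5S)-5-(2-iodoethyl)-2,6,6-trimethylcyclohex-1-en-1-yl]-3-methylpenta-2,4-dienenitrile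
Product: 32 [2-[(1S)-3-[(1E,3E)-4-cyano-3-methylbuta-1,3-dien-1-yl]-2,2,4-trimethylcyclohex-3-en-1-yl]ethyl]triphenylphosphonium iodide
Conditions: PPh3, MeCN, 80 °C
Reagents that add atoms: triphenylphosphine, c1ccc(cc1)P(c1ccccc1)c1ccccc1
Why: SN2 quaternisation of PPh3 by the unhindered primary iodide under neutral conditions that the conjugated nitrile tolerates.

Step 23
Reactants: 32 [2-[(1S)-3-[(1E,3E)-4-cyano-3-methylbuta-1,3-dien-1-yl]-2,2,4-trimethylcyclohex-3-en-1-yl]ethyl]triphenylphosphonium iodide; 33 2,2-dimethyl-1,3-dioxan-5-one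
Product: 35 (2E,4E)-5-[(5S)-5-[2-(2,2-dimethyl-1,3-dioxan-5-ylidene)ethyl]-2,6,6-trimethylcyclohex-1-en-1-yl]-3-methylpenta-2,4-dienenitrile, via arm ylide 34 (not isolated)
Conditions: NaN(SiMe3)2 (1.0 equiv), THF, −78 °C; then 33, −78 °C → rt
Reagents that add atoms: none
Why: Wittig olefination of a symmetrical ketone by a non-stabilised ylide raises no geometry question and installs the trisubstituted arm alkene with the diol masked as its acetonide, the phosphonium α-CH2 being the most acidic site and the nitrile unreactive at −78 °C.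

Step 24
Reactants: 35 (2E,4E)-5-[(5S)-5-[2-(2,2-dimethyl-1,3-dioxan-5-ylidene)ethyl]-2,6,6-trimethylcyclohex-1-en-1-yl]-3-methylpenta-2,4-dienenitrile
Product: 37 (2E,4E)-5-[(5S)-5-[4-hydroxy-3-(hydroxymethyl)but-2-en-1-yl]-2,6,6-trimethylcyclohex-1-en-1-yl]-3-methylpenta-2,4-dienal, via acetonide aldehyde 36 (not isolated)
Conditions: i-Bu2AlH (1.3 equiv), toluene, −78 °C; then 1 M aq. HCl, THF, 0 °C → rt
Reagents that add atoms: water, O
Why: Partial reduction of the nitrile by i-Bu2AlH stops at the aluminium aldimine, and aqueous acid hydrolyses it to the aldehyde and then cleaves the isopropylidene acetal, so the diol is set free before any acid-sensitive long polyene exists.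

Step 25
Reactants: 19 [(2E,4E,6E,8E,10E,12E)-2,7,11-trimethyl-13-[(5R)-2,6,6-trimethyl-5-(3-methylbut-2-en-1-yl)cyclohex-1-en-1-yl]trideca-2,4,6,8,10,12-hexaen-1-yl]triphenylphosphonium bromide; 37 (2E,4E)-5-[(5S)-5-[4-hydroxy-3-(hydroxymethyl)but-2-en-1-yl]-2,6,6-trimethylcyclohex-1-en-1-yl]-3-methylpenta-2,4-dienal
Product: 39 (all-E,2R,2'S)-2-(3-methylbut-2-en-1-yl)-2'-[4-hydroxy-3-(hydroxymethyl)but-2-en-1-yl]-β,β-carotene, via C30 ylide 38 (not isolated)
Conditions: NaOMe (1.1 equiv), MeOH/CH2Cl2, 0 °C → rt, dark; then EtOH, 75 °C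
Reagents that add atoms: none
Why: Wittig olefination forms C11'=C12' under alkoxide conditions that tolerate free hydroxyl groups, heating should convert the 11'Z isomer into the all-E compound, and both C2 centres are remote from the reacting atoms.

**Compound list**

1 | (4R)-limonene 1,2-oxide [(4R)-1-methyl-4-(prop-1-en-2-yl)-7-oxabicyclo[4.1.0]heptane, cis/trans mixture] | CC12OC1C[C@@H](CC2)C(C)=C | starting material
2 | (3R)-6-oxo-3-(prop-1-en-2-yl)heptanal | C=C(C)[C@@H](CC=O)CCC(C)=O | intermediate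
3 | (5R)-7-hydroxy-5-(prop-1-en-2-yl)heptan-2-one | C=C(C)[C@@H](CCO)CCC(C)=O | intermediate
4 | (3R)-6-methyl-3-(prop-1-en-2-yl)oct-7-yne-1,6-diol (C6 epimers) | C=C(C)[C@@H](CCO)CCC(C)(O)C#C | intermediate
5 | (3R)-6-hydroxy-6-methyl-3-(prop-1-en-2-yl)oct-7-yn-1-yl acetate (C6 epimers) | C=C(C)[C@@H](CCOC(C)=O)CCC(C)(O)C#C | intermediate
6 | 2-methoxypropene | COC(C)=C | starting material
7 | (3R)-6-methyl-3-(prop-1-en-2-yl)-6-(prop-1-en-2-yloxy)oct-7-yn-1-yl acetate | C=C(C)[C@@H](CCOC(C)=O)CCC(C)(OC(C)=C)C#C | intermediate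
8 | (3R)-6-methyl-10-oxo-3-(prop-1-en-2-yl)undeca-6,7-dien-1-yl acetate | C=C(C)[C@@H](CCOC(C)=O)CCC(C)=C=CCC(C)=O | intermediate
9 | (3R,6E,8E)-6-methyl-10-oxo-3-(prop-1-en-2-yl)undeca-6,8-dien-1-yl acetate | C=C(C)[C@@H](CCOC(C)=O)CC/C(C)=C/C=C/C(C)=O | intermediate
10 | 2-[(1R)-2,2,4-trimethyl-3-[(E)-3-oxobut-1-en-1-yl]cyclohex-3-en-1-yl]ethyl acetate | CC(=O)/C=C/C1=C(C)CC[C@H](CCOC(C)=O)C1(C)C | intermediate
11 | (1E)-1-[(5R)-5-(2-hydroxyethyl)-2,6,6-trimethylcyclohex-1-en-1-yl]-3-methylpenta-1,4-dien-3-ol (C3 epimers) | C=CC(C)(O)/C=C/C1=C(C)CC[C@H](CCO)C1(C)C | intermediate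
12 | 2-[(1R)-3-[(1E)-3-hydroxy-3-methylpenta-1,4-dien-1-yl]-2,2,4-trimethylcyclohex-3-en-1-yl]acetaldehyde | C=CC(C)(O)/C=C/C1=C(C)CC[C@H](CC=O)C1(C)C | intermediate
13 | (1E)-3-methyl-1-[(5R)-2,6,6-trimethyl-5-(3-methylbut-2-en-1-yl)cyclohex-1-en-1-yl]penta-1,4-dien-3-ol | C=CC(C)(O)/C=C/C1=C(C)CC[C@H](CC=C(C)C)C1(C)C | intermediate
14 | [(2E,4E)-3-methyl-5-[(5R)-2,6,6-trimethyl-5-(3-methylbut-2-en-1-yl)cyclohex-1-en-1-yl]penta-2,4-dien-1-yl]triphenylphosphonium bromide | CC(C)=CC[C@H]1CCC(C)=C(/C=C/C(C)=C/C[P+](c2ccccc2)(c2ccccc2)c2ccccc2)C1(C)C.[Br-] | intermediate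
15 | (2E,4E,6E)-2,7-dimethylocta-2,4,6-trienedial | O=C/C(C)=C/C=C/C=C(C)/C=O | starting material
16 | triphenyl[(2E,4E)-3-methyl-5-[(5R)-2,6,6-trimethyl-5-(3-methylbut-2-en-1-yl)cyclohex-1-en-1-yl]penta-2,4-dien-1-ylidene]phosphorane | CC(C)=CC[C@H]1CCC(C)=C(/C=C/C(C)=C/C=P(c2ccccc2)(c2ccccc2)c2ccccc2)C1(C)C | intermediate
17 | (2E,4E,6E,8E,10E,12E)-2,7,11-trimethyl-13-[(5R)-2,6,6-trimethyl-5-(3-methylbut-2-en-1-yl)cyclohex-1-en-1-yl]trideca-2,4,6,8,10,12-hexaenal | CC(C)=CC[C@H]1CCC(C)=C(/C=C/C(C)=C/C=C/C(C)=C/C=C/C=C(C)/C=O)C1(C)C | intermediate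
18 | (2E,4E,6E,8E,10E,12E)-2,7,11-trimethyl-13-[(5R)-2,6,6-trimethyl-5-(3-methylbut-2-en-1-yl)cyclohex-1-en-1-yl]trideca-2,4,6,8,10,12-hexaen-1-ol | CC(C)=CC[C@H]1CCC(C)=C(/C=C/C(C)=C/C=C/C(C)=C/C=C/C=C(C)/CO)C1(C)C | intermediate
19 | [(2E,4E,6E,8E,10E,12E)-2,7,11-trimethyl-13-[(5R)-2,6,6-trimethyl-5-(3-methylbut-2-en-1-yl)cyclohex-1-en-1-yl]trideca-2,4,6,8,10,12-hexaen-1-yl]triphenylphosphonium bromide | CC(C)=CC[C@H]1CCC(C)=C(/C=C/C(C)=C/C=C/C(C)=C/C=C/C=C(C)/C[P+](c2ccccc2)(c2ccccc2)c2ccccc2)C1(C)C.[Br-] | intermediate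
20 | (4S)-limonene 1,2-oxide [(4S)-1-methyl-4-(prop-1-en-2-yl)-7-oxabicyclo[4.1.0]heptane, cis/trans mixture] | CC12OC1C[C@H](CC2)C(C)=C | starting material
21 | (3S)-6-oxo-3-(prop-1-en-2-yl)heptanal | C=C(C)[C@H](CC=O)CCC(C)=O | intermediate
22 | (5S)-7-hydroxy-5-(prop-1-en-2-yl)heptan-2-one | C=C(C)[C@H](CCO)CCC(C)=O | intermediate
23 | (3S)-6-methyl-3-(prop-1-en-2-yl)oct-7-yne-1,6-diol (C6 epimers) | C=C(C)[C@H](CCO)CCC(C)(O)C#C | intermediate
24 | (3S)-6-hydroxy-6-methyl-3-(prop-1-en-2-yl)oct-7-yn-1-yl acetate (C6 epimers) | C=C(C)[C@H](CCOC(C)=O)CCC(C)(O)C#C | intermediate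
25 | (3S)-6-methyl-3-(prop-1-en-2-yl)-6-(prop-1-en-2-yloxy)oct-7-yn-1-yl acetate | C=C(C)[C@H](CCOC(C)=O)CCC(C)(OC(C)=C)C#C | intermediate
26 | (3S)-6-methyl-10-oxo-3-(prop-1-en-2-yl)undeca-6,7-dien-1-yl acetate | C=C(C)[C@H](CCOC(C)=O)CCC(C)=C=CCC(C)=O | intermediate
27 | (3S,6E,8E)-6-methyl-10-oxo-3-(prop-1-en-2-yl)undeca-6,8-dien-1-yl acetate | C=C(C)[C@H](CCOC(C)=O)CC/C(C)=C/C=C/C(C)=O | intermediate
28 | 2-[(1S)-2,2,4-trimethyl-3-[(E)-3-oxobut-1-en-1-yl]cyclohex-3-en-1-yl]ethyl acetate | CC(=O)/C=C/C1=C(C)CC[C@@H](CCOC(C)=O)C1(C)C | intermediate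
29 | 2-[(1S)-3-[(1E,3E)-4-cyano-3-methylbuta-1,3-dien-1-yl]-2,2,4-trimethylcyclohex-3-en-1-yl]ethyl acetate | N#C/C=C(C)/C=C/C1=C(C)CC[C@@H](CCOC(C)=O)C1(C)C | intermediate
30 | (2E,4E)-5-[(5S)-5-(2-hydroxyethyl)-2,6,6-trimethylcyclohex-1-en-1-yl]-3-methylpenta-2,4-dienenitrile | N#C/C=C(C)/C=C/C1=C(C)CC[C@@H](CCO)C1(C)C | intermediate
31 | (2E,4E)-5-[(5S)-5-(2-iodoethyl)-2,6,6-trimethylcyclohex-1-en-1-yl]-3-methylpenta-2,4-dienenitrile | N#C/C=C(C)/C=C/C1=C(C)CC[C@@H](CCI)C1(C)C | intermediate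
32 | [2-[(1S)-3-[(1E,3E)-4-cyano-3-methylbuta-1,3-dien-1-yl]-2,2,4-trimethylcyclohex-3-en-1-yl]ethyl]triphenylphosphonium iodide | N#C/C=C(C)/C=C/C1=C(C)CC[C@@H](CC[P+](c2ccccc2)(c2ccccc2)c2ccccc2)C1(C)C.[I-] | intermediate
33 | 2,2-dimethyl-1,3-dioxan-5-one | CC1(C)OCC(=O)CO1 | starting material
34 | (2E,4E)-3-methyl-5-[(5S)-2,6,6-trimethyl-5-[2-(triphenylphosphoranylidene)ethyl]cyclohex-1-en-1-yl]penta-2,4-dienenitrile | N#C/C=C(C)/C=C/C1=C(C)CC[C@@H](CC=P(c2ccccc2)(c2ccccc2)c2ccccc2)C1(C)C | intermediate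
35 | (2E,4E)-5-[(5S)-5-[2-(2,2-dimethyl-1,3-dioxan-5-ylidene)ethyl]-2,6,6-trimethylcyclohex-1-en-1-yl]-3-methylpenta-2,4-dienenitrile | N#C/C=C(C)/C=C/C1=C(C)CC[C@@H](CC=C2COC(C)(C)OC2)C1(C)C | intermediate
36 | (2E,4E)-5-[(5S)-5-[2-(2,2-dimethyl-1,3-dioxan-5-ylidene)ethyl]-2,6,6-trimethylcyclohex-1-en-1-yl]-3-methylpenta-2,4-dienal | O=C/C=C(C)/C=C/C1=C(C)CC[C@@H](CC=C2COC(C)(C)OC2)C1(C)C | intermediate
37 | (2E,4E)-5-[(5S)-5-[4-hydroxy-3-(hydroxymethyl)but-2-en-1-yl]-2,6,6-trimethylcyclohex-1-en-1-yl]-3-methylpenta-2,4-dienal | O=C/C=C(C)/C=C/C1=C(C)CC[C@@H](CC=C(CO)CO)C1(C)C | intermediate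
38 | triphenyl[(2E,4E,6E,8E,10E,12E)-2,7,11-trimethyl-13-[(5R)-2,6,6-trimethyl-5-(3-methylbut-2-en-1-yl)cyclohex-1-en-1-yl]trideca-2,4,6,8,10,12-hexaen-1-ylidene]phosphorane | CC(C)=CC[C@H]1CCC(C)=C(/C=C/C(C)=C/C=C/C(C)=C/C=C/C=C(C)/C=P(c2ccccc2)(c2ccccc2)c2ccccc2)C1(C)C | intermediate
39 | (all-E,2R,2'S)-2-(3-methylbut-2-en-1-yl)-2'-[4-hydroxy-3-(hydroxymethyl)but-2-en-1-yl]-β,β-carotene (CNP0213288.1) | CC(C)=CC[C@H]1CCC(C)=C(/C=C/C(C)=C/C=C/C(C)=C/C=C/C=C(C)/C=C/C=C(C)/C=C/C2=C(C)CC[C@@H](CC=C(CO)CO)C2(C)C)C1(C)C | target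

**Step count and risks**

Total step count: 25 (steps 1–13 for the ring A half, steps 14–24 for the ring B half, step 25 for the union).
Longest linear sequence: 14 steps (steps 1–13 and 25, from 1 to 39); the ring B branch has 12 (steps 14–25).

Steps most likely to fail:

1. Step 6. The C1 cation may lose the proton on C2 to give the isopropylidene isomer, or suffer a 1,2-hydride shift, faster than it closes the ring. In sulfuric acid the achiral alkene is reprotonated and cyclizes, so the configuration at C2 erodes; solvolysis of the acetate and oligomerisation are lesser concerns. Fallback: the cation is generated aprotically, so that any alkene formed by elimination cannot re-enter. Starting from 9, dry HCl in CH2Cl2 at −78 °C should add to the isopropenyl group in the Markovnikov sense to give the tertiary chloride (3R,6E,8E)-3-(2-chloropropan-2-yl)-6-methyl-10-oxoundeca-6,8-dien-1-yl acetate F1. Ionisation with SnCl4 in the presence of 2,6-di-tert-butylpyridine as proton trap (CH2Cl2, −78 °C) should then close C1–C6 and give, after kinetic proton loss, the non-conjugated ring isomer 2-[(1R)-4,6,6-trimethyl-5-[(E)-3-oxobut-1-en-1-yl]cyclohex-3-en-1-yl]ethyl acetate F2. With C1 now quaternary, a brief treatment with cold concentrated H2SO4 can move the ring alkene into conjugation without access to C2, and the route is rejoined at 10.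

2. Step 19. This is the same process as in step 6, in the enantiomeric series: erosion of the C2' configuration by reversible deprotonation of the cation before ring closure. Fallback: the same detour in mirror image. From 27, HCl addition gives (3S,6E,8E)-3-(2-chloropropan-2-yl)-6-methyl-10-oxoundeca-6,8-dien-1-yl acetate F3. SnCl4 with 2,6-di-tert-butylpyridine gives 2-[(1S)-4,6,6-trimethyl-5-[(E)-3-oxobut-1-en-1-yl]cyclohex-3-en-1-yl]ethyl acetate F4, and acid isomerization returns to the route at 28.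

3. Step 23. The basic ylide may deprotonate the α,α'-dialkoxy ketone instead of adding to it, or may attack the conjugated nitrile, so that the arm alkene forms poorly. Fallback: the polarity is reversed, with the arm as electrophile. From 30, Parikh–Doering oxidation gives (2E,4E)-3-methyl-5-[(5S)-2,6,6-trimethyl-5-(2-oxoethyl)cyclohex-1-en-1-yl]penta-2,4-dienenitrile F5. Knoevenagel condensation with dimethyl malonate (piperidine, AcOH, toluene, water removal) gives dimethyl 2-[2-[(1S)-3-[(1E,3E)-4-cyano-3-methylbuta-1,3-dien-1-yl]-2,2,4-trimethylcyclohex-3-en-1-yl]ethylidene]propanedioate F6. Excess i-Bu2AlH at −78 °C should reduce both esters to the allylic diol and the nitrile to the aldimine, and mild aqueous acid then gives 37, where the route is rejoined.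

**Further compounds**

F1 | step 6 | (3R,6E,8E)-3-(2-chloropropan-2-yl)-6-methyl-10-oxoundeca-6,8-dien-1-yl acetate | CC(C)(Cl)[C@@H](CCOC(C)=O)CC/C(C)=C/C=C/C(C)=O
F2 | step 6 | 2-[(1R)-4,6,6-trimethyl-5-[(E)-3-oxobut-1-en-1-yl]cyclohex-3-en-1-yl]ethyl acetate (C5 epimers) | CC(=O)/C=C/C1C(C)=CC[C@H](CCOC(C)=O)C1(C)C
F3 | step 19 | (3S,6E,8E)-3-(2-chloropropan-2-yl)-6-methyl-10-oxoundeca-6,8-dien-1-yl acetate | CC(C)(Cl)[C@H](CCOC(C)=O)CC/C(C)=C/C=C/C(C)=O
F4 | step 19 | 2-[(1S)-4,6,6-trimethyl-5-[(E)-3-oxobut-1-en-1-yl]cyclohex-3-en-1-yl]ethyl acetate (C5 epimers) | CC(=O)/C=C/C1C(C)=CC[C@@H](CCOC(C)=O)C1(C)C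
F5 | step 23 | (2E,4E)-3-methyl-5-[(5S)-2,6,6-trimethyl-5-(2-oxoethyl)cyclohex-1-en-1-yl]penta-2,4-dienenitrile | N#C/C=C(C)/C=C/C1=C(C)CC[C@@H](CC=O)C1(C)C
F6 | step 23 | dimethyl 2-[2-[(1S)-3-[(1E,3E)-4-cyano-3-methylbuta-1,3-dien-1-yl]-2,2,4-trimethylcyclohex-3-en-1-yl]ethylidene]propanedioate | N#C/C=C(C)/C=C/C1=C(C)CC[C@@H](CC=C(C(=O)OC)C(=O)OC)C1(C)C
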